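**Strategy.** The butenolide (ring atoms O1, C2, C3, C4, C5) is read as a masked (Z)-2-en-4-ynoic acid: the enol-lactone bond O1–C5 and the exocyclic Z alkene arise together when a carboxylate adds across an alkyne. In one operation (E)-2,3-dibromoacrylic acid is coupled through its β-bromide to the terminal alkyne of a C23 polyenyne that already carries the acetylenic ring, and the enynoic acid so formed lactonises in the flask to a 3-bromo-(Z)-5-ylidenebutenolide. The surviving C3 bromide then accepts the epoxycyclohexyl vinylstannane by Stille coupling. Both six-membered rings derive from (−)-actinol through one common enol triflate.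

Key step: step 15

Remark: (−)-actinol (1) and (2E)-3-methylpent-2-en-4-yn-1-ol (12) are taken as purchasable; TBS = tert-butyldimethylsilyl.

**Step 1**
Reactants: 1 (−)-actinol
Product: 2 (4R,6R)-4-(TBSO)-2,2,6-trimethylcyclohexan-1-one
Conditions: TBSCl, imidazole, DMF, 25 °C
Reagents that add atoms: tert-butyldimethylsilyl chloride, CC(C)(C)[Si](C)(C)Cl
Why: Imidazole-promoted silylation of the secondary alcohol (silyl ether formation) leaves the hindered ketone and the carbinol stereocentre untouched.

**Step 2**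
Reactants: 2 silyl ether of actinol
Product: 4 (4R)-4-(TBSO)-2,6,6-trimethylcyclohex-1-en-1-yl trifluoromethanesulfonate, via lithium enolate 3 (not isolated)
Conditions: LiN(iPr)2, THF, −78 °C; then PhNTf2, −78 → 0 °C
Reagents that add atoms: N-phenylbis(trifluoromethanesulfonimide), O=S(=O)(N(c1ccccc1)S(=O)(=O)C(F)(F)F)C(F)(F)F
Why: The ketone can enolise only toward the methyl-bearing carbon because the other α-carbon is quaternary, so a single enolate forms and is O-sulfonylated (enol triflate formation), which deliberately erases the methyl-bearing stereocentre.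

**Step 3**
Reactants: 4 enol triflate
Product: 5 methyl (4R)-4-(TBSO)-2,6,6-trimethylcyclohex-1-ene-1-carboxylate
Conditions: Pd(OAc)2 (5 mol%), PPh3, CO (1 atm), MeOH, Et3N, DMF, 60 °C
Reagents that add atoms: carbon monoxide, [C-]#[O+]; methanol, CO
Why: Palladium-catalysed methoxycarbonylation of an alkenyl triflate (oxidative addition, CO insertion, methanolysis) installs the one-carbon unit on the hindered tetrasubstituted alkene.

**Step 4**
Reactants: 5 methyl ester
Product: 6 [(4R)-4-(TBSO)-2,6,6-trimethylcyclohex-1-en-1-yl]methanol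
Conditions: iBu2AlH, CH2Cl2, −78 → 0 °C
Reagents that add atoms: none
Why: Hydride reduction of the conjugated ester by iBu2AlH gives the allylic alcohol by 1,2-reduction and spares the silyl ether.

**Step 5**
Reactants: 6 allylic alcohol
Product: 7 [(1R,4S,6R)-4-(TBSO)-2,2,6-trimethyl-7-oxabicyclo[4.1.0]heptan-1-yl]methanol
Conditions: Ti(OiPr)4 (10 mol%), D-(−)-diethyl tartrate (12 mol%), tBuOOH, 4 Å sieves, CH2Cl2, −20 °C
Reagents that add atoms: tert-butyl hydroperoxide, CC(C)(C)OO
Why: In this Sharpless asymmetric epoxidation the titanium tartrate complex binds the allylic alcohol and, with D-(−)-diethyl tartrate, should deliver oxygen to the alkene face opposite the silyloxy group, so both epoxide stereocentres are set by reagent control, expected to be reinforced by the steric bias of the substrate.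

**Step 6**
Reactants: 7 epoxy alcohol
Product: 8 (1S,4S,6R)-4-(TBSO)-2,2,6-trimethyl-7-oxabicyclo[4.1.0]heptane-1-carbaldehyde
Conditions: Pr4N[RuO4] (5 mol%), N-methylmorpholine N-oxide, 4 Å sieves, CH2Cl2, 25 °C
Reagents that add atoms: none
Why: Ley–Griffith oxidation takes the primary alcohol to the aldehyde under neutral conditions that spare the epoxide, and the aldehyde has no α-hydrogen to epimerise.

**Step 7**
Reactants: 8 epoxy aldehyde
Product: 9 (1S,4S,6R)-4-(TBSO)-1-[(E)-2-iodoethenyl]-2,2,6-trimethyl-7-oxabicyclo[4.1.0]heptane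
Conditions: CrCl2, CHI3, THF, 0 → 25 °C
Reagents that add atoms: iodoform, IC(I)I
Why: In this Takai iodo-olefination the geminal dichromium species formed from CHI3 and CrCl2 adds to the aldehyde and eliminates through the less crowded arrangement, which should give the E vinyl iodide, the quaternary α-carbon favouring E further.

**Step 8**
Reactants: 9 vinyl iodide
Product: 11 tributyl{(E)-2-[(1S,4S,6R)-4-(TBSO)-2,2,6-trimethyl-7-oxabicyclo[4.1.0]heptan-1-yl]ethenyl}stannane, via alkenyllithium 10 (not isolated)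
Conditions: tBuLi (2 equiv), Et2O, −78 °C; then Bu3SnCl, −78 → 0 °C
Reagents that add atoms: tributyltin chloride, CCCC[Sn](Cl)(CCCC)CCCC
Why: Iodine–lithium exchange proceeds with retention of alkene geometry and the alkenyllithium is trapped at tin, while the tetrasubstituted epoxide and the silyl ether are inert at −78 °C.

**Step 9**
Reactants: 4 enol triflate; 12 (2E)-3-methylpent-2-en-4-yn-1-ol
Product: 13 (2E)-5-[(4R)-4-(TBSO)-2,6,6-trimethylcyclohex-1-en-1-yl]-3-methylpent-2-en-4-yn-1-ol
Conditions: Pd(PPh3)4 (5 mol%), CuI (10 mol%), iPr2NH, DMF, 50 °C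
Reagents that add atoms: none
Why: Sonogashira coupling of the alkenyl triflate to the terminal alkyne forms the ring–alkyne bond, tolerates the free hydroxyl and carries the E alkene of 12 over unchanged.

**Step 10**
Reactants: 13 dienynol
Product: 14 (2E)-5-[(4R)-4-(TBSO)-2,6,6-trimethylcyclohex-1-en-1-yl]-3-methylpent-2-en-4-ynal
Conditions: MnO2, CH2Cl2, 25 °C
Reagents that add atoms: none
Why: MnO2 oxidises the allylic alcohol selectively to the conjugated aldehyde without over-oxidation.

**Step 11**
Reactants: 14 enynal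
Product: 15 (2E,4E)-7-[(4R)-4-(TBSO)-2,6,6-trimethylcyclohex-1-en-1-yl]-5-methylhepta-2,4-dien-6-ynal
Conditions: Ph3P=CHCHO, toluene, 80 °C
Reagents that add atoms: (triphenylphosphoranylidene)acetaldehyde, O=CC=P(c1ccccc1)(c1ccccc1)c1ccccc1
Why: Wittig two-carbon homologation by the stabilised formylmethylene ylide should give the E enal, as stabilised ylides react under thermodynamic control.

**Step 12**
Reactants: 12 (2E)-3-methylpent-2-en-4-yn-1-ol
Product: 16 (3E)-5-bromo-3-methylpent-3-en-1-yne
Conditions: PBr3, pyridine (cat.), Et2O, 0 °C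
Reagents that add atoms: phosphorus tribromide, BrP(Br)Br
Why: Bromide displaces the phosphite ester of the primary allylic alcohol in an SN2 reaction that keeps the E geometry of the trisubstituted alkene.

**Step 13**
Reactants: 16 allylic bromide; 15 dienynal
Product: 19 (4R)-1-[(3E,5E,7E,9E)-3,10-dimethyldodeca-3,5,7,9-tetraene-1,11-diyn-1-yl]-4-(TBSO)-2,6,6-trimethylcyclohex-1-ene, via phosphonium bromide 17 (not isolated), via phosphorus ylide 18 (not isolated)
Conditions: PBu3, THF, 25 °C; then KOtBu (1 equiv), −78 °C; then 15, −78 → 25 °C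
Reagents that add atoms: none
Why: In this E-selective Wittig olefination of an allylic trialkylphosphonium ylide, PBu3 quaternises the bromide, KOtBu removes the phosphonium α-proton in preference to the less acidic alkyne C–H, and the tributylphosphorus ylide should give the new disubstituted alkene with E geometry.

**Step 14**
Reactants: 20 propiolic acid
Product: 21 (2E)-2,3-dibromoprop-2-enoic acid
Conditions: Br2, LiBr (cat.), CH2Cl2, 0 → 25 °C, dark
Reagents that add atoms: bromine, BrBr
Why: Ionic anti addition of bromine across the alkyne (bromide opening of the bromonium ion) should give the trans dibromide, in which the β-bromine is cis to the carboxyl group and no hydrogen is anti to a bromine.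

**Step 15**
Reactants: 19 polyenyne; 21 (2E)-2,3-dibromoprop-2-enoic acid
Product: 23 (5Z)-3-bromo-5-ylidenefuran-2(5H)-one bearing the polyenyne chain, via bromo enynoic acid 22 (not isolated)
Conditions: Pd(PPh3)4 (5 mol%), CuI (10 mol%), Et3N (5 equiv), MeCN/THF, 25 °C, dark; 21 in slight excess
Reagents that add atoms: none
Why: Zerovalent palladium inserts into the β C–Br bond of the triethylammonium salt of 21 (the vinylogous acyl bromide position, more electrophilic and less hindered than the α C–Br), the copper acetylide of 19 transmetalates and reductive elimination gives enynoic acid 22 with the alkyne cis to the carboxylate, whose oxygen then adds across the metal-coordinated alkyne anti to the metal before protodemetalation releases the lactone. The closest known reaction type is the tandem Sonogashira coupling–lactonisation of (Z)-3-halopropenoic acids with terminal alkynes to (Z)-γ-alkylidenebutenolides. The ring (O1, C2, C3, C4, C5) closes in the 5-exo-dig mode by forming the O1–C5 bond. No stereocentre is created; the Z geometry of the exocyclic alkene at C5 follows from anti oxymetalation and protonation with retention, which places the polyene chain cis to O1. The step needs 5-exo over 6-endo closure, which the amine-buffered palladium/copper conditions and the cis carboxylate favour, and it needs mono-coupling, which the lower reactivity of the α-bromide left on C3 and the excess of 21 should secure.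

**Step 16**
Reactants: 23 bromobutenolide; 11 alkenylstannane
Product: 24 bis-TBS ether of the target
Conditions: Pd2(dba)3 (2.5 mol%), AsPh3 (20 mol%), NMP, 40 °C, dark
Reagents that add atoms: none
Why: Stille coupling (oxidative addition into the C3–Br bond, tin-to-palladium transmetalation accelerated by AsPh3, reductive elimination) forms the C3–vinyl bond with retention of the E geometry under neutral conditions that should spare the epoxide and the enol lactone.

**Step 17**
Reactants: 24 bis-TBS ether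
Product: 25 target CNP0180336.1
Conditions: Bu4NF, AcOH, THF, 0 → 25 °C
Reagents that add atoms: none
Why: Fluoride cleaves both secondary silyl ethers, and the acetic acid buffer keeps basic fluoride from opening the enol lactone while exposing the epoxide to no strong acid, so no stereocentre is affected.

**Compound list**

1 | (−)-actinol, (4R,6R)-4-hydroxy-2,2,6-trimethylcyclohexan-1-one | C[C@H]1C(=O)C(C)(C)C[C@H](O)C1 | starting material
2 | (4R,6R)-4-(TBSO)-2,2,6-trimethylcyclohexan-1-one | C[C@H]1C(=O)C(C)(C)C[C@H](O[Si](C)(C)C(C)(C)C)C1 | intermediate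
3 | lithium (4R)-4-(TBSO)-2,6,6-trimethylcyclohex-1-en-1-olate | [Li+].[O-]C1=C(C)C[C@@H](O[Si](C)(C)C(C)(C)C)CC1(C)C | intermediate
4 | (4R)-4-(TBSO)-2,6,6-trimethylcyclohex-1-en-1-yl trifluoromethanesulfonate | CC1=C(OS(=O)(=O)C(F)(F)F)C(C)(C)C[C@H](O[Si](C)(C)C(C)(C)C)C1 | intermediate
5 | methyl (4R)-4-(TBSO)-2,6,6-trimethylcyclohex-1-ene-1-carboxylate | COC(=O)C1=C(C)C[C@@H](O[Si](C)(C)C(C)(C)C)CC1(C)C | intermediate
6 | [(4R)-4-(TBSO)-2,6,6-trimethylcyclohex-1-en-1-yl]methanol | OCC1=C(C)C[C@@H](O[Si](C)(C)C(C)(C)C)CC1(C)C | intermediate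
7 | [(1R,4S,6R)-4-(TBSO)-2,2,6-trimethyl-7-oxabicyclo[4.1.0]heptan-1-yl]methanol, epoxide trans to the silyloxy group | OC[C@@]12O[C@]1(C)C[C@@H](O[Si](C)(C)C(C)(C)C)CC2(C)C | intermediate
8 | (1S,4S,6R)-4-(TBSO)-2,2,6-trimethyl-7-oxabicyclo[4.1.0]heptane-1-carbaldehyde | O=C[C@@]12O[C@]1(C)C[C@@H](O[Si](C)(C)C(C)(C)C)CC2(C)C | intermediate
9 | (1S,4S,6R)-4-(TBSO)-1-[(E)-2-iodoethenyl]-2,2,6-trimethyl-7-oxabicyclo[4.1.0]heptane | I/C=C/[C@@]12O[C@]1(C)C[C@@H](O[Si](C)(C)C(C)(C)C)CC2(C)C | intermediate
10 | (E)-alkenyllithium derived from 9 | [Li]/C=C/[C@@]12O[C@]1(C)C[C@@H](O[Si](C)(C)C(C)(C)C)CC2(C)C | intermediate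
11 | tributyl{(E)-2-[(1S,4S,6R)-4-(TBSO)-2,2,6-trimethyl-7-oxabicyclo[4.1.0]heptan-1-yl]ethenyl}stannane | CCCC[Sn](CCCC)(CCCC)/C=C/[C@@]12O[C@]1(C)C[C@@H](O[Si](C)(C)C(C)(C)C)CC2(C)C | intermediate
12 | (2E)-3-methylpent-2-en-4-yn-1-ol | C#C/C(C)=C/CO | starting material
13 | (2E)-5-[(4R)-4-(TBSO)-2,6,6-trimethylcyclohex-1-en-1-yl]-3-methylpent-2-en-4-yn-1-ol | CC1=C(C#C/C(C)=C/CO)C(C)(C)C[C@H](O[Si](C)(C)C(C)(C)C)C1 | intermediate
14 | (2E)-5-[(4R)-4-(TBSO)-2,6,6-trimethylcyclohex-1-en-1-yl]-3-methylpent-2-en-4-ynal | CC1=C(C#C/C(C)=C/C=O)C(C)(C)C[C@H](O[Si](C)(C)C(C)(C)C)C1 | intermediate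
15 | (2E,4E)-7-[(4R)-4-(TBSO)-2,6,6-trimethylcyclohex-1-en-1-yl]-5-methylhepta-2,4-dien-6-ynal | CC1=C(C#C/C(C)=C/C=C/C=O)C(C)(C)C[C@H](O[Si](C)(C)C(C)(C)C)C1 | intermediate
16 | (3E)-5-bromo-3-methylpent-3-en-1-yne | C#C/C(C)=C/CBr | intermediate
17 | tributyl[(2E)-3-methylpent-2-en-4-yn-1-yl]phosphonium bromide | C#C/C(C)=C/C[P+](CCCC)(CCCC)CCCC.[Br-] | intermediate
18 | tributyl[(2E)-3-methylpent-2-en-4-yn-1-ylidene]phosphorane | C#C/C(C)=C/C=P(CCCC)(CCCC)CCCC | intermediate
19 | (4R)-1-[(3E,5E,7E,9E)-3,10-dimethyldodeca-3,5,7,9-tetraene-1,11-diyn-1-yl]-4-(TBSO)-2,6,6-trimethylcyclohex-1-ene | CC1=C(C#C/C(C)=C/C=C/C=C/C=C(C)/C#C)C(C)(C)C[C@H](O[Si](C)(C)C(C)(C)C)C1 | intermediate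
20 | propiolic acid (prop-2-ynoic acid) | C#CC(=O)O | starting material
21 | (2E)-2,3-dibromoprop-2-enoic acid | OC(=O)/C(Br)=C\Br | intermediate
22 | (2E,6E,8E,10E,12E)-2-bromo-6,13-dimethyl-15-[(4R)-4-(TBSO)-2,6,6-trimethylcyclohex-1-en-1-yl]pentadeca-2,6,8,10,12-pentaene-4,14-diynoic acid | CC1=C(C#C/C(C)=C/C=C/C=C/C=C(C)/C#C/C=C(Br)\C(=O)O)C(C)(C)C[C@H](O[Si](C)(C)C(C)(C)C)C1 | intermediate
23 | (5Z)-3-bromo-5-[(2E,4E,6E,8E)-2,9-dimethyl-11-[(4R)-4-(TBSO)-2,6,6-trimethylcyclohex-1-en-1-yl]undeca-2,4,6,8-tetraen-10-yn-1-ylidene]furan-2(5H)-one | CC1=C(C#C/C(C)=C/C=C/C=C/C=C(C)/C=C2C=C(Br)C(=O)O/2)C(C)(C)C[C@H](O[Si](C)(C)C(C)(C)C)C1 | intermediate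
24 | bis-TBS ether of the target (both ring hydroxyls silylated) | CC1=C(C#C/C(C)=C/C=C/C=C/C=C(C)/C=C2C=C(/C=C/[C@@]34O[C@]3(C)C[C@@H](O[Si](C)(C)C(C)(C)C)CC4(C)C)C(=O)O/2)C(C)(C)C[C@H](O[Si](C)(C)C(C)(C)C)C1 | intermediate
25 | CNP0180336.1, (5Z)-ylidenebutenolide with the (3S,5R,6S)-5,6-epoxy-3-hydroxy ring and the (3R)-3-hydroxy acetylenic ring | CC1=C(C#C/C(C)=C/C=C/C=C/C=C(C)/C=C2C=C(/C=C/[C@@]34O[C@]3(C)C[C@@H](O)CC4(C)C)C(=O)O/2)C(C)(C)C[C@H](O)C1 | target

**Step count and risks**

Total steps: 17. Longest linear sequence: 10 steps (1, 2, 3, 4, 5, 6, 7, 8, 16, 17).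

Steps most likely to fail:

1. Step 15. Zerovalent palladium may insert into the α C–Br bond or react a second time at the C3–Br bond of the product, the carboxylate may close 6-endo to the pyranone, and the copper acetylide may homocouple. The fallback separates coupling from ring closure and changes the metal that closes the ring; it sets out from 19 and 21 and comes back to the route at 23. Acid 21 is esterified (EtOH, H2SO4 cat.) to ethyl (2E)-2,3-dibromoprop-2-enoate F1. Sonogashira coupling of F1 with 19 (PdCl2(PPh3)2, CuI, Et3N, THF) gives the ethyl ester of the bromo enynoic acid F2. Saponification (LiOH, THF/H2O, 0 °C) gives acid 22, now isolated, and AgNO3 (10 mol%) in acetone closes it 5-exo-dig to 23.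

2. Step 13. E selectivity at the new alkene may be incomplete, and the base may deprotonate the terminal alkyne so that an acetylide adds to aldehyde 15. The fallback moves the carbanion to the ring half and keeps the free alkyne in the electrophile; it sets out from 13 and 12 and comes back at 19. Alcohol 13 is brominated (CBr4, PPh3) to the allylic bromide F3, and Arbuzov reaction with P(OEt)3 gives the diethyl phosphonate F4. Alcohol 12 is oxidised (MnO2) to (2E)-3-methylpent-2-en-4-ynal F5 and homologated with Ph3P=CHCHO to (2E,4E)-5-methylhepta-2,4-dien-6-ynal F6. Horner–Wadsworth–Emmons reaction of F4 (NaN(SiMe3)2, THF, −78 °C) with F6 should give 19 with the E alkene.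

3. Step 17. Basic fluoride may open or isomerise the enol lactone, and the buffered reagent may cleave the two hindered silyl ethers incompletely. The fallback removes the silyl groups before the fragments are joined; it sets out from 11 and 19 and comes back at 25. Bu4NF converts 11 to the hydroxy stannane F7 and 19 to the hydroxy polyenyne F8. F8 and 21 undergo the tandem coupling–lactonisation of step 15 through the hydroxy bromo enynoic acid F9 to the hydroxy bromobutenolide F10, and Stille coupling of F10 with F7 gives 25 directly.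

**Further compounds**

F1 | step 15 | ethyl (2E)-2,3-dibromoprop-2-enoate | CCOC(=O)/C(Br)=C\Br
F2 | step 15 | ethyl ester of bromo enynoic acid 22 | CC1=C(C#C/C(C)=C/C=C/C=C/C=C(C)/C#C/C=C(Br)\C(=O)OCC)C(C)(C)C[C@H](O[Si](C)(C)C(C)(C)C)C1
F3 | step 13 | (4R)-1-[(3E)-5-bromo-3-methylpent-3-en-1-yn-1-yl]-4-(TBSO)-2,6,6-trimethylcyclohex-1-ene | CC1=C(C#C/C(C)=C/CBr)C(C)(C)C[C@H](O[Si](C)(C)C(C)(C)C)C1
F4 | step 13 | diethyl {(2E)-5-[(4R)-4-(TBSO)-2,6,6-trimethylcyclohex-1-en-1-yl]-3-methylpent-2-en-4-yn-1-yl}phosphonate | CC1=C(C#C/C(C)=C/CP(=O)(OCC)OCC)C(C)(C)C[C@H](O[Si](C)(C)C(C)(C)C)C1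
F5 | step 13 | (2E)-3-methylpent-2-en-4-ynal | C#C/C(C)=C/C=O
F6 | step 13 | (2E,4E)-5-methylhepta-2,4-dien-6-ynal | C#C/C(C)=C/C=C/C=O
F7 | step 17 | hydroxy stannane, desilylated 11 | CCCC[Sn](CCCC)(CCCC)/C=C/[C@@]12O[C@]1(C)C[C@@H](O)CC2(C)C
F8 | step 17 | hydroxy polyenyne, desilylated 19 | CC1=C(C#C/C(C)=C/C=C/C=C/C=C(C)/C#C)C(C)(C)C[C@H](O)C1
F9 | step 17 | hydroxy bromo enynoic acid, desilylated 22 | CC1=C(C#C/C(C)=C/C=C/C=C/C=C(C)/C#C/C=C(Br)\C(=O)O)C(C)(C)C[C@H](O)C1
F10 | step 17 | hydroxy bromobutenolide, desilylated 23 | CC1=C(C#C/C(C)=C/C=C/C=C/C=C(C)/C=C2C=C(Br)C(=O)O/2)C(C)(C)C[C@H](O)C1
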